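**Strategy.** Everything rests on cutting ring B between C8 and C9. C8 (the exocyclic methylene carbon) and C13 (the β-carbon of the enoic acid) are read as a latent 1,5-diketone along C8–C9–C11–C12–C13. An intramolecular de Mayo reaction makes this diketone in one operation. The enol C8=C12 of a β-diketone adds to a C9=C11 vinyl group, closing ring B (C8–C9) and a cyclobutane (C11–C12). Cyclobutane strain then drives retro-aldol cleavage of C8–C12, which moves the oxobutyl chain from C8 to C9. The precursor is a monocyclic ring A compound cut out of (+)-dehydroabietic acid, which supplies C4, C5 and C10. C9 settles thermodynamically beside the C8 ketone.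

Key step: step 9

Remark: labdane numbering is used for every compound, including the abietane and seco stages, where C8 and C9 are the two ring C carbons bonded to C7 and C10. α and β are used as in the usual labdane drawing. Commercial dehydroabietic acid is assumed to be the natural (+)-(1R,4aS,10aR) enantiomer.

Step 1
Reactants: 1 (+)-dehydroabietic acid
Product: 2 dehydroabietinol
Conditions: LiAlH4, THF, 0 °C to reflux; aqueous NaOH work-up
Reagents that add atoms: none
Why: LiAlH4 reduction of the hindered C18 acid should give the neopentyl alcohol, and C4 (β-CH3), C5 (α-H) and C10 (β-CH3) are taken over unchanged from the chiral pool.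

Step 2
Reactants: 2 dehydroabietinol
Product: 3 dehydroabietinyl acetate
Conditions: Ac2O, pyridine, DMAP (cat.), CH2Cl2, rt
Reagents that add atoms: acetic anhydride CC(=O)OC(C)=O
Why: DMAP-catalysed acylation installs the C18 acetate of the target at once, so it serves as the only protecting group of the route.

Step 3
Reactants: 3 dehydroabietinyl acetate
Product: 4 ring A seco-diacid
Conditions: RuCl3·xH2O (cat.), NaIO4 (excess), CCl4/MeCN/H2O, rt
Reagents that add atoms: sodium periodate [Na+].[O-]I(=O)(=O)=O; water O
Why: RuO4 degradation of an alkylbenzene (catalytic RuCl3 with NaIO4) should burn aromatic ring C down to its two attachment carbons C8 and C9, which remain as carboxylic acids, so ring B is opened between C8 and C9 without touching C4, C5 or C10.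

Step 4
Reactants: 4 ring A seco-diacid
Product: 5 seco-diol
Conditions: BH3·THF, THF, 0 °C to rt; aqueous work-up
Reagents that add atoms: none
Why: Borane reduces carboxylic acids through acyloxyboranes much faster than esters, so both acids, including the tertiary C9 acid, should go to primary alcohols while the acetate stays.

Step 5
Reactants: 5 seco-diol
Product: 6 seco-dialdehyde
Conditions: (COCl)2, DMSO, CH2Cl2, −78 °C; Et3N, −78 to 0 °C; used without delay
Reagents that add atoms: none
Why: Swern oxidation stops at the aldehyde for both the unhindered C8 alcohol and the neopentyl C9 alcohol, and the cold, brief exposure to base limits aldol chemistry of the 1,6-dialdehyde.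

Step 6
Reactants: 7 acetyl chloride; 8 (trimethylsilyl)diazomethane
Product: 10 diazoacetone, via silyl diazoketone 9 (not isolated)
Conditions: 8 (2 equiv), THF/MeCN, 0 °C; aqueous NaHCO3 work-up; used as a CH2Cl2 solution
Reagents that add atoms: none
Why: This is acylation of a diazoalkane by an acid chloride (the diazoketone synthesis of the Arndt–Eistert sequence), in which the second equivalent of 8 scavenges HCl and the C-silyl group is lost on aqueous work-up.

Step 7
Reactants: 6 seco-dialdehyde; 10 diazoacetone
Product: 11 β-diketo aldehyde
Conditions: SnCl2 (cat.), 10 (1 equiv, slow addition), CH2Cl2, 0 °C to rt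
Reagents that add atoms: none
Why: Roskamp-type homologation (Lewis-acid-promoted addition of the diazoketone, 1,2-hydride shift, loss of N2) turns RCHO directly into RCOCH2COCH3, and with one equivalent of 10 the α-unbranched C8 aldehyde should react while the neopentyl C9 aldehyde on quaternary C10 is too hindered to compete.

Step 8
Reactants: 11 β-diketo aldehyde
Product: 12 vinyl β-diketone
Conditions: Ph3PCH3Br, NaN(SiMe3)2 (ylide in excess, about 3 equiv), THF, −78 °C to rt; aqueous NH4Cl
Reagents that add atoms: methyltriphenylphosphonium bromide C[P+](c1ccccc1)(c1ccccc1)c1ccccc1.[Br-]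
Why: In this Wittig methylenation the first equivalent of ylide deprotonates the β-diketone, whose enolate is thereby masked against olefination, and further ylide converts the non-enolisable C9 aldehyde into the C9=C11 vinyl group.

Step 9
Reactants: 12 vinyl β-diketone
Product: 14 8,13-diketone (C9 epimer mixture), via cyclobutanol photoadduct 13 (not isolated)
Conditions: hν (medium-pressure Hg lamp, Pyrex filter), degassed cyclohexane, high dilution, rt
Reagents that add atoms: none
Why: Excitation of the hydrogen-bonded enol (C12=C8–OH conjugated with the C13 carbonyl) should give a triplet that bonds from C8 to C9 of the vinyl group; the 1,4-biradical at C12 and C11 collapses to cyclobutanol 13, whose strained β-hydroxy ketone unit undergoes spontaneous retro-aldol cleavage of C8–C12 to give 1,5-diketone 14. This is an intramolecular de Mayo reaction, that is a [2+2] photocycloaddition followed by retro-aldol fragmentation. Ring B closes in a 6-exo mode through the four-atom tether C7–C6–C5–C10 in a chair-like fold with both arms equatorial on ring A, and the cyclobutane C8–C9–C11–C12 closes by biradical recombination in the straight (fused) sense. The stereocentres at C8 and C12 are erased by the fragmentation, so C9 is the only one that remains; it may arise as an epimer mixture from cis- and trans-fused 13, but because it lies α to the new C8 ketone it is under thermodynamic control, and the equatorial 9β chain (9α-H) is the sink reached in steps 10 and 11. The step needs straight rather than crossed addition and reaction through the C8 enol rather than the C13 enol: 6-exo closure is preferred over 7-endo closure as in 6-heptenyl radicals, the fully substituted C10 and the trans-diequatorial arms favour folding, and the C13 enol would have to close a seven-membered ring. The strongly absorbing enol screens the weakly absorbing product ketones, and high dilution suppresses intermolecular addition.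

Step 10
Reactants: 14 8,13-diketone (C9 epimer mixture); 15 allyl diethylphosphonoacetate
Product: 16 allyl 8-oxo enoate
Conditions: NaH, 15 (excess), THF, 0 to 40 °C
Reagents that add atoms: none
Why: Horner–Wadsworth–Emmons olefination should pick the unhindered C13 methyl ketone over the α-branched C8 ring ketone flanked by C9 and C10 and should favour the E-enoate (the minor Z isomer is removed by chromatography), while excess sodiophosphonate equilibrates C9 through the C8 enolate towards the equatorial 9β-chain epimer.

Step 11
Reactants: 16 allyl 8-oxo enoate
Product: 17 allyl ester of the target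
Conditions: Ph3PCH3Br, NaN(SiMe3)2, THF/toluene, 0 to 50 °C
Reagents that add atoms: methyltriphenylphosphonium bromide C[P+](c1ccccc1)(c1ccccc1)c1ccccc1.[Br-]
Why: In this Wittig methylenation of the hindered C8 ketone the basic ylide keeps C9 equilibrating by enolisation, and only the 9α-H epimer has an open α face at C8, so any residual 9-epimer should be funnelled into the natural configuration, which is then locked.

Step 12
Reactants: 17 allyl ester of the target
Product: 18 target acid
Conditions: Pd(PPh3)4 (cat.), morpholine, THF, rt; dilute acid work-up
Reagents that add atoms: none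
Why: In this Tsuji–Trost deallylation zerovalent palladium ionises only the allyl ester and morpholine traps the π-allyl unit, which leaves the alkyl acetate, the exocyclic methylene group and the E-enoic acid untouched.

**Compound list**

1 | (+)-dehydroabietic acid, (1R,4aS,10aR)-abieta-8,11,13-trien-18-oic acid | CC(C)c1ccc2c(c1)CC[C@H]3[C@](C)(C(=O)O)CCC[C@]23C | starting material
2 | dehydroabietinol (abieta-8,11,13-trien-18-ol) | CC(C)c1ccc2c(c1)CC[C@H]3[C@](C)(CO)CCC[C@]23C | intermediate
3 | dehydroabietinyl acetate (18-acetoxyabieta-8,11,13-triene) | CC(C)c1ccc2c(c1)CC[C@H]3[C@](C)(COC(C)=O)CCC[C@]23C | intermediate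
4 | ring A seco-diacid, (1S,2S,3R)-3-(acetoxymethyl)-2-(2-carboxyethyl)-1,3-dimethylcyclohexane-1-carboxylic acid (C8 and C9 as CO2H) | OC(=O)CC[C@H]1[C@](C)(COC(C)=O)CCC[C@]1(C)C(=O)O | intermediate
5 | seco-diol, [(1R,2R,3S)-3-(hydroxymethyl)-2-(3-hydroxypropyl)-1,3-dimethylcyclohexyl]methyl acetate | OCCC[C@H]1[C@](C)(COC(C)=O)CCC[C@]1(C)CO | intermediate
6 | seco-dialdehyde, [(1R,2S,3S)-3-formyl-1,3-dimethyl-2-(3-oxopropyl)cyclohexyl]methyl acetate | O=CCC[C@H]1[C@](C)(COC(C)=O)CCC[C@]1(C)C=O | intermediate
7 | acetyl chloride | CC(=O)Cl | starting material
8 | (trimethylsilyl)diazomethane | C[Si](C)(C)C=[N+]=[N-] | starting material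
9 | silyl diazoketone, 1-diazo-1-(trimethylsilyl)propan-2-one | CC(=O)C(=[N+]=[N-])[Si](C)(C)C | intermediate
10 | diazoacetone (1-diazopropan-2-one) | CC(=O)C=[N+]=[N-] | intermediate
11 | β-diketo aldehyde, [(1R,2S,3S)-2-(3,5-dioxohexyl)-3-formyl-1,3-dimethylcyclohexyl]methyl acetate (drawn as the diketo tautomer) | CC(=O)CC(=O)CC[C@H]1[C@](C)(COC(C)=O)CCC[C@]1(C)C=O | intermediate
12 | vinyl β-diketone, [(1R,2R,3R)-2-(3,5-dioxohexyl)-3-ethenyl-1,3-dimethylcyclohexyl]methyl acetate (drawn as the diketo tautomer) | CC(=O)CC(=O)CC[C@H]1[C@](C)(COC(C)=O)CCC[C@]1(C)C=C | intermediate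
13 | cyclobutanol photoadduct: ring B fused to the cyclobutane C8–C9–C11–C12, OH on C8, acetyl on C12 (C8, C9, C12 unassigned) | CC(=O)C1CC2C1(O)CC[C@H]3[C@](C)(COC(C)=O)CCC[C@]23C | intermediate
14 | 18-acetoxy-14,15,17-trinorlabdane-8,13-dione (C9 epimer mixture) | O=C1CC[C@H]2[C@](C)(COC(C)=O)CCC[C@]2(C)C1CCC(C)=O | intermediate
15 | allyl diethylphosphonoacetate | CCOP(=O)(CC(=O)OCC=C)OCC | starting material
16 | allyl (13E)-18-acetoxy-8-oxo-17-norlabd-13-en-15-oate (9α-H, 9β chain) | O=C1CC[C@H]2[C@](C)(COC(C)=O)CCC[C@]2(C)[C@H]1CC/C(C)=C/C(=O)OCC=C | intermediate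
17 | allyl (13E)-18-acetoxylabda-8(17),13-dien-15-oate | C=C1CC[C@H]2[C@](C)(COC(C)=O)CCC[C@]2(C)[C@H]1CC/C(C)=C/C(=O)OCC=C | intermediate
18 | (4R,5R,9S,10R,13E)-18-acetoxylabda-8(17),13-dien-15-oic acid (CNP0360430.2) | C=C1CC[C@H]2[C@](C)(COC(C)=O)CCC[C@]2(C)[C@H]1CC/C(C)=C/C(=O)O | target

**Total step count:** 12. **Longest linear sequence:** 11 (steps 1–5 and 7–12).

**Steps most likely to fail**

1. **Step 9.** Possible failures:
   - inefficient cycloaddition across the four-atom tether;
   - crossed instead of straight addition, which after fragmentation would enlarge the new ring to seven members;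
   - secondary photolysis of the product.

   The fallback closes the same ring by radical chemistry. It sets out from 6 and comes back at 17.
   - The unhindered C8 aldehyde alone is homologated with lithiated (trimethylsilyl)diazomethane (Colvin rearrangement, THF, −78 °C) to the alkynyl aldehyde F1.
   - Wittig reaction of the C9 aldehyde with the ylide from commercial [2-(2-methyl-1,3-dioxolan-2-yl)ethyl]triphenylphosphonium bromide gives the (Z)-enyne ketal F2.
   - Bu3SnH with AIBN (slow addition, benzene, 80 °C) adds a stannyl radical reversibly to the alkyne terminus, and the C8 vinyl radical closes ring B 6-exo onto C9. Allylic strain of the Z-alkene holds C12 away from C5, so the chain should end up equatorial. The product is the vinylstannane ketal F3.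
   - Aqueous HCl in THF removes tin and the dioxolane in one operation to give the methyl ketone F4.
   - Horner–Wadsworth–Emmons reaction of F4 with 15 gives 17.

2. **Step 3.** Possible failures:
   - benzylic oxidation at C7 competing with ring degradation, which would shorten the C5 arm by one carbon;
   - hydroxylation of tertiary C–H bonds;
   - incomplete breakdown of ring C.

   The fallback activates ring C as a phenol before cleavage. It sets out from 3 and comes back at 4.
   - Friedel–Crafts acetylation at C12 (AcCl, AlCl3, CH2Cl2) gives the 12-acetyl compound F5.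
   - Baeyer–Villiger oxidation (mCPBA, CH2Cl2) gives the aryl acetate F6.
   - Chemoselective aminolysis of the aryl ester (pyrrolidine, 0 °C) gives the phenol F7.
   - The electron-rich ring of F7 is cleaved by ozone (CH2Cl2/MeOH, −78 °C, then H2O2/HCO2H) faster than any C–H bond is attacked, which gives 4.

3. **Step 10.** Possible failures:
   - base-induced intramolecular aldol reaction of the 1,5-diketone (C16 enolate onto C8);
   - incomplete discrimination between the two ketones.

   The fallback sets out from 14 and comes back at 18.
   - Both ketones are methylenated at once with excess Ph3P=CH2. The methyl ketone reacts first, which removes the aldol partner, and C9 equilibrates before the slow olefination at C8. The product is the bis-methylene compound F8.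
   - Cross-metathesis of the unhindered C13=C16 alkene with acrylic acid (Hoveyda–Grubbs second-generation catalyst, CH2Cl2, 40 °C) gives 18 directly, with the flanked C8=C17 methylene group as a spectator.
   - This path is shorter but is expected to control the E geometry less well, which is why it is not the first choice.

**Further compounds**

F1 | step 9 | alkynyl aldehyde, [(1R,2S,3S)-2-(but-3-ynyl)-3-formyl-1,3-dimethylcyclohexyl]methyl acetate | C#CCC[C@H]1[C@](C)(COC(C)=O)CCC[C@]1(C)C=O
F2 | step 9 | (Z)-enyne ketal (C9=C11 Z-alkene, C13 as ethylene ketal, C8≡C17 alkyne) | C#CCC[C@H]1[C@](C)(COC(C)=O)CCC[C@]1(C)/C=C\CC2(C)OCCO2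
F3 | step 9 | vinylstannane ketal, 18-acetoxy-17-(tributylstannyl)-14,15-dinorlabd-8(17)-en-13-one ethylene ketal | CCCC[Sn](CCCC)(CCCC)C=C1CC[C@H]2[C@](C)(COC(C)=O)CCC[C@]2(C)[C@H]1CCC3(C)OCCO3
F4 | step 9 | methyl ketone, 18-acetoxy-14,15-dinorlabd-8(17)-en-13-one | C=C1CC[C@H]2[C@](C)(COC(C)=O)CCC[C@]2(C)[C@H]1CCC(C)=O
F5 | step 3 | 12-acetyl compound, 12-acetyl-18-acetoxyabieta-8,11,13-triene | CC(C)c1c(C(C)=O)cc2c(c1)CC[C@H]3[C@](C)(COC(C)=O)CCC[C@]23C
F6 | step 3 | aryl acetate, 12,18-diacetoxyabieta-8,11,13-triene | CC(C)c1c(OC(C)=O)cc2c(c1)CC[C@H]3[C@](C)(COC(C)=O)CCC[C@]23C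
F7 | step 3 | phenol, 18-acetoxyabieta-8,11,13-trien-12-ol | CC(C)c1c(O)cc2c(c1)CC[C@H]3[C@](C)(COC(C)=O)CCC[C@]23C
F8 | step 10 | bis-methylene compound, 18-acetoxy-14,15-dinorlabda-8(17),13(16)-diene | C=C1CC[C@H]2[C@](C)(COC(C)=O)CCC[C@]2(C)[C@H]1CCC(C)=C
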